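**Plan**
- Retrosynthesis first cuts the C8–CH2 bond to the pyrone (ring C), then the two C2–CH3 bonds of the dihydropyran (ring B), and last C3–C4 together with O1–C2.
- Enabling feature: C4–C4a–C8a–O1 of rings A/B is a latent ortho-quinone methide and C2–C3(O) a latent alkoxyketene, so ring B and the C3 stereocentre can be made in one step with C2 as a lactone carbonyl.
- Forward: phloroacetophenone is taken to a silyloxybenzyl bromide; annulation with benzyloxyketene closes ring B as a dihydrocoumarin.
- Two methyl groups on C2 then open the lactone, acid recloses O1–C2, and hydrogenolysis frees the three hydroxyls.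
- Ring C is built separately from methyl 3-oxopentanoate and joined last through a CH2 at C8.
- The only stereocentre, C3 (R), is set by the cinchona ester catalyst in the annulation and is not touched afterwards.

Key step: step 8

Remark: O-benzoylquinine is assigned to the (R) centre by analogy with its facial sense in related ketene enolate reactions; this is an assumption, and O-benzoylquinidine would be taken if the sense proved opposite.

**Step 1**
Reactants: 1 2',4',6'-trihydroxyacetophenone
Product: 2 2',6'-dihydroxy-4'-(methoxymethoxy)acetophenone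
Conditions: MOMCl (1.05 equiv), iPr2NEt, CH2Cl2, 0 °C
Reagents that add atoms: chloromethyl methyl ether, COCCl
Why: The para hydroxyl is the only one not hydrogen-bonded to the acetyl group, so one equivalent of the chloromethyl ether should alkylate it selectively (regioselective O-alkylation).

**Step 2**
Reactants: 2 2',6'-dihydroxy-4'-(methoxymethoxy)acetophenone
Product: 3 2',6'-bis(benzyloxy)-4'-(methoxymethoxy)acetophenone
Conditions: BnBr, K2CO3, DMF, 70 °C
Reagents that add atoms: benzyl bromide, BrCc1ccccc1
Why: Forcing Williamson etherification benzylates both chelated hydroxyls, and the acetal at the para oxygen is stable to base.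

**Step 3**
Reactants: 3 2',6'-bis(benzyloxy)-4'-(methoxymethoxy)acetophenone
Product: 4 2',6'-bis(benzyloxy)-4'-hydroxyacetophenone
Conditions: HCl (cat.), MeOH–THF, 45 °C
Reagents that add atoms: none
Why: Acid-catalysed acetal exchange with methanol removes the methoxymethyl group, while benzyl ethers and the hindered ketone are inert to dilute acid.

**Step 4**
Reactants: 4 2',6'-bis(benzyloxy)-4'-hydroxyacetophenone
Product: 6 3-acetyl-2,4-bis(benzyloxy)-6-hydroxybenzaldehyde, via hydroxymethyl phenol 5 (not isolated)
Conditions: MgCl2, Et3N, (CH2O)n, MeCN, reflux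
Reagents that add atoms: formaldehyde (as paraformaldehyde), C=O
Why: In the Casnati–Skattebøl ortho-formylation the magnesium phenoxide delivers formaldehyde to the ortho carbon and a second formaldehyde oxidises the hydroxymethyl group; the two ortho positions are equivalent, so one aldehyde should result.

**Step 5**
Reactants: 6 3-acetyl-2,4-bis(benzyloxy)-6-hydroxybenzaldehyde
Product: 7 3-acetyl-2,4-bis(benzyloxy)-6-(tert-butyldimethylsilyloxy)benzaldehyde
Conditions: TBSCl, imidazole, DMF, rt
Reagents that add atoms: tert-butyldimethylsilyl chloride, CC(C)(C)[Si](C)(C)Cl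
Why: Standard silylation of an acidic phenol gives the aryl silyl ether that fluoride will later cleave.

**Step 6**
Reactants: 7 3-acetyl-2,4-bis(benzyloxy)-6-(tert-butyldimethylsilyloxy)benzaldehyde
Product: 8 1-[2,6-bis(benzyloxy)-4-(tert-butyldimethylsilyloxy)-3-(hydroxymethyl)phenyl]ethanone
Conditions: NaBH4, THF–MeOH, −20 °C, short reaction time, pH 7 quench
Reagents that add atoms: none
Why: Borohydride reduces the aldehyde far faster than the twisted, doubly ortho-substituted aryl ketone, and cold, brief, buffered conditions limit silyl migration to the new benzylic oxygen.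

**Step 7**
Reactants: 8 1-[2,6-bis(benzyloxy)-4-(tert-butyldimethylsilyloxy)-3-(hydroxymethyl)phenyl]ethanone
Product: 9 1-[2,6-bis(benzyloxy)-3-(bromomethyl)-4-(tert-butyldimethylsilyloxy)phenyl]ethanone
Conditions: CBr4, PPh3, CH2Cl2, 0 °C; short silica plug, used at once
Reagents that add atoms: carbon tetrabromide, BrC(Br)(Br)Br
Why: The neutral Appel reaction converts the electron-rich benzylic alcohol to the bromide without touching the silyl ether; the labile bromide is carried forward directly.

**Step 8**
Reactants: 9 1-[2,6-bis(benzyloxy)-3-(bromomethyl)-4-(tert-butyldimethylsilyloxy)phenyl]ethanone; 10 benzyloxyacetyl chloride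
Product: 13 (3R)-6-acetyl-3,5,7-tris(benzyloxy)chroman-2-one, via benzyloxyketene 11 (not isolated), via ortho-quinone methide 12 (not isolated)
Conditions: O-benzoylquinine (15 mol %), iPr2NEt, CsF, 18-crown-6, THF, −78 → −40 °C, slow addition of 10
Reagents that add atoms: none
Why: Fluoride removes the silyl group of 9 and the phenoxide expels bromide to give the transient methide 12, while iPr2NEt dehydrochlorinates 10 to ketene 11, which O-benzoylquinine captures as a chiral ammonium enolate. The enolate carbon adds to the exocyclic CH2 of 12 in a Michael step that restores the aromatic ring (C3–C4), and the phenoxide then attacks the acylammonium carbonyl (O1–C2) and releases the catalyst. The closest known reaction type is the cinchona-ester-catalysed formal four plus two annulation of acid-chloride-derived ketene enolates with ortho-quinone methides, and fluoride-triggered release of unsubstituted methides from silyloxybenzyl bromides is established in related azolium enolate annulations. Ring B closes by a 6-exo-trig acyl substitution. C3 is the only new stereocentre and, since the methide CH2 is not prochiral, it is decided solely by which enolate face the bound catalyst leaves open; O-benzoylquinine is expected to give (R). The step needs C-alkylation of the methide to outrun methide dimerisation and phenoxide O-acylation; this should be secured by slow addition of 10, by the para acetyl group that polarises the methide, and by methide release only as fast as fluoride dissolves.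

**Step 9**
Reactants: 13 (3R)-6-acetyl-3,5,7-tris(benzyloxy)chroman-2-one
Product: 15 1-{2,6-bis(benzyloxy)-3-[(2R)-2-(benzyloxy)-3-hydroxy-3-methylbutyl]-4-hydroxyphenyl}ethanone, via methyl ketone 14 (not isolated)
Conditions: MeLi (2.3 equiv), CeCl3, THF, −78 → −40 °C; aq. NH4Cl
Reagents that add atoms: methyllithium, [Li]C
Why: Double organocerium addition to an aryl lactone (the classical dihydrocoumarin opening) should be chemoselective because the aryl ester and then the alpha-alkoxy ketone are much more electrophilic than the hindered acetyl group, which is further deactivated by the para phenoxide once the lactone opens, and the weakly basic reagent spares the C3 hydrogen.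

**Step 10**
Reactants: 15 1-{2,6-bis(benzyloxy)-3-[(2R)-2-(benzyloxy)-3-hydroxy-3-methylbutyl]-4-hydroxyphenyl}ethanone
Product: 16 1-[(3R)-3,5,7-tris(benzyloxy)-2,2-dimethylchroman-6-yl]ethanone
Conditions: TsOH·H2O (10 mol %), toluene, 60 °C
Reagents that add atoms: none
Why: Acid-catalysed cyclodehydration lets the only free phenol trap the ionised tertiary carbinol in a six-membered closure (O1–C2); C3 is not a reacting centre and the benzylated C5 oxygen cannot compete.

**Step 11**
Reactants: 16 1-[(3R)-3,5,7-tris(benzyloxy)-2,2-dimethylchroman-6-yl]ethanone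
Product: 17 1-[(3R)-3,5,7-trihydroxy-2,2-dimethylchroman-6-yl]ethanone
Conditions: H2 (1 atm), Pd/C (10 wt %), EtOAc–MeOH, rt
Reagents that add atoms: none
Why: Hydrogenolysis cleaves the two aryl benzyl ethers and the secondary benzyl ether, while the ketone, which becomes a hydrogen-bonded vinylogous acid, and the chroman ether should survive.

**Step 12**
Reactants: 18 methyl 3-oxopentanoate; 19 N-methoxy-N-methylpropanamide
Product: 20 methyl 4-methyl-3,5-dioxoheptanoate
Conditions: LiN(iPr)2 (2.1 equiv), THF, 0 °C; then 19, −78 → 0 °C; aq. HCl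
Reagents that add atoms: none
Why: The beta-keto ester dianion is acylated at its more reactive gamma carbon, and the chelated tetrahedral adduct of the Weinreb amide prevents over-addition (dianion gamma-acylation).

**Step 13**
Reactants: 20 methyl 4-methyl-3,5-dioxoheptanoate
Product: 21 6-ethyl-4-hydroxy-5-methyl-2H-pyran-2-one
Conditions: DBU, toluene, reflux; aq. HCl
Reagents that add atoms: none
Why: Base-mediated lactonisation of the C5 enolate oxygen onto the ester, with loss of methanol, is the standard closure of 3,5-dioxo esters to 4-hydroxy-2-pyrones.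

**Step 14**
Reactants: 17 1-[(3R)-3,5,7-trihydroxy-2,2-dimethylchroman-6-yl]ethanone; 21 6-ethyl-4-hydroxy-5-methyl-2H-pyran-2-one
Product: 24 3-{[(3R)-6-acetyl-3,5,7-trihydroxy-2,2-dimethylchroman-8-yl]methyl}-6-ethyl-4-hydroxy-5-methyl-2H-pyran-2-one, via Mannich base 22 (not isolated), via methylenepyrandione 23 (not isolated)
Conditions: 21, CH2=NMe2 I (Eschenmoser's salt), CH2Cl2, rt; then 17, 40 °C
Reagents that add atoms: N,N-dimethylmethyleneiminium iodide, C=[N+](C)C.[I-]
Why: A Mannich reaction at C3 of the pyrone followed by loss of dimethylamine gives a methylene dione that the acylphloroglucinol ring attacks at C8, its only free aromatic position (Mannich–elimination–Michael coupling known for methylene-bridged acylphloroglucinol pyrones).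

**Compound list**
1 | 2',4',6'-trihydroxyacetophenone | CC(=O)c1c(O)cc(O)cc1O | starting material
2 | 2',6'-dihydroxy-4'-(methoxymethoxy)acetophenone | CC(=O)c1c(O)cc(OCOC)cc1O | intermediate
3 | 2',6'-bis(benzyloxy)-4'-(methoxymethoxy)acetophenone | CC(=O)c1c(OCc2ccccc2)cc(OCOC)cc1OCc1ccccc1 | intermediate
4 | 2',6'-bis(benzyloxy)-4'-hydroxyacetophenone | CC(=O)c1c(OCc2ccccc2)cc(O)cc1OCc1ccccc1 | intermediate
5 | 1-[2,6-bis(benzyloxy)-4-hydroxy-3-(hydroxymethyl)phenyl]ethanone (not isolated) | CC(=O)c1c(OCc2ccccc2)cc(O)c(CO)c1OCc1ccccc1 | intermediate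
6 | 3-acetyl-2,4-bis(benzyloxy)-6-hydroxybenzaldehyde | CC(=O)c1c(OCc2ccccc2)cc(O)c(C=O)c1OCc1ccccc1 | intermediate
7 | 3-acetyl-2,4-bis(benzyloxy)-6-(tert-butyldimethylsilyloxy)benzaldehyde | CC(=O)c1c(OCc2ccccc2)cc(O[Si](C)(C)C(C)(C)C)c(C=O)c1OCc1ccccc1 | intermediate
8 | 1-[2,6-bis(benzyloxy)-4-(tert-butyldimethylsilyloxy)-3-(hydroxymethyl)phenyl]ethanone | CC(=O)c1c(OCc2ccccc2)cc(O[Si](C)(C)C(C)(C)C)c(CO)c1OCc1ccccc1 | intermediate
9 | 1-[2,6-bis(benzyloxy)-3-(bromomethyl)-4-(tert-butyldimethylsilyloxy)phenyl]ethanone | CC(=O)c1c(OCc2ccccc2)cc(O[Si](C)(C)C(C)(C)C)c(CBr)c1OCc1ccccc1 | intermediate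
10 | benzyloxyacetyl chloride | O=C(Cl)COCc1ccccc1 | starting material
11 | benzyloxyketene (not isolated) | O=C=COCc1ccccc1 | intermediate
12 | 4-acetyl-3,5-bis(benzyloxy)-6-methylidenecyclohexa-2,4-dien-1-one (ortho-quinone methide, not isolated) | CC(=O)C1=C(OCc2ccccc2)C(=C)C(=O)C=C1OCc1ccccc1 | intermediate
13 | (3R)-6-acetyl-3,5,7-tris(benzyloxy)chroman-2-one | CC(=O)c1c(OCc2ccccc2)cc2c(c1OCc1ccccc1)C[C@@H](OCc1ccccc1)C(=O)O2 | intermediate
14 | (3R)-4-[3-acetyl-2,4-bis(benzyloxy)-6-hydroxyphenyl]-3-(benzyloxy)butan-2-one (not isolated) | CC(=O)c1c(OCc2ccccc2)cc(O)c(C[C@@H](OCc2ccccc2)C(C)=O)c1OCc1ccccc1 | intermediate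
15 | 1-{2,6-bis(benzyloxy)-3-[(2R)-2-(benzyloxy)-3-hydroxy-3-methylbutyl]-4-hydroxyphenyl}ethanone | CC(=O)c1c(OCc2ccccc2)cc(O)c(C[C@@H](OCc2ccccc2)C(C)(C)O)c1OCc1ccccc1 | intermediate
16 | 1-[(3R)-3,5,7-tris(benzyloxy)-2,2-dimethylchroman-6-yl]ethanone | CC(=O)c1c(OCc2ccccc2)cc2c(c1OCc1ccccc1)C[C@@H](OCc1ccccc1)C(C)(C)O2 | intermediate
17 | 1-[(3R)-3,5,7-trihydroxy-2,2-dimethylchroman-6-yl]ethanone | CC(=O)c1c(O)cc2c(c1O)C[C@@H](O)C(C)(C)O2 | intermediate
18 | methyl 3-oxopentanoate | CCC(=O)CC(=O)OC | starting material
19 | N-methoxy-N-methylpropanamide | CCC(=O)N(C)OC | starting material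
20 | methyl 4-methyl-3,5-dioxoheptanoate | CCC(=O)C(C)C(=O)CC(=O)OC | intermediate
21 | 6-ethyl-4-hydroxy-5-methyl-2H-pyran-2-one | CCc1oc(=O)cc(O)c1C | intermediate
22 | 3-[(dimethylamino)methyl]-6-ethyl-4-hydroxy-5-methyl-2H-pyran-2-one (not isolated) | CCc1oc(=O)c(CN(C)C)c(O)c1C | intermediate
23 | 6-ethyl-5-methyl-3-methylidene-2H-pyran-2,4(3H)-dione (not isolated) | CCC1=C(C)C(=O)C(=C)C(=O)O1 | intermediate
24 | 3-{[(3R)-6-acetyl-3,5,7-trihydroxy-2,2-dimethylchroman-8-yl]methyl}-6-ethyl-4-hydroxy-5-methyl-2H-pyran-2-one | CCc1oc(=O)c(Cc2c(O)c(C(C)=O)c(O)c3c2OC(C)(C)[C@H](O)C3)c(O)c1C | target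

**Totals**
Total step count: 14. Longest linear sequence: 12 (steps 1–11 and 14); steps 12–13 form the pyrone branch.

**Steps most likely to fail**

Step 8. The methide may dimerise, or the freed phenoxide may be O-acylated by the ketene before C–C bond formation. Fluoride may also divert the acid chloride, and the enolate face may be poorly differentiated. The fallback makes the same two bonds one after the other under auxiliary control, setting out from bromide 9 and acid chloride 10. Acid chloride 10 is joined to lithiated (4S)-4-benzyloxazolidin-2-one to give (4S)-4-benzyl-3-[(benzyloxy)acetyl]oxazolidin-2-one F1. Its sodium enolate (NaN(SiMe3)2, THF, −78 °C) is alkylated by 9 on the face away from the benzyl group (auxiliary-controlled glycolate alkylation, C3–C4), giving (4S)-3-{(2R)-3-[3-acetyl-2,4-bis(benzyloxy)-6-(tert-butyldimethylsilyloxy)phenyl]-2-(benzyloxy)propanoyl}-4-benzyloxazolidin-2-one F2. Bu4NF buffered with AcOH then frees the phenol, which attacks the exocyclic imide carbonyl and expels the auxiliary (O1–C2), and the route is rejoined at lactone 13.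

Step 9. The methyl nucleophile may attack the acetyl carbonyl before the lactone has opened, or deprotonation at C3 may erode the stereocentre. The fallback sets out from lactone 13 and puts the protecting phenoxide in place before any carbon nucleophile is present. Aminolysis with Me2AlN(OMe)Me (from AlMe3 and MeONHMe·HCl, CH2Cl2, 0 °C) opens the aryl ester to (2R)-3-[3-acetyl-2,4-bis(benzyloxy)-6-hydroxyphenyl]-2-(benzyloxy)-N-methoxy-N-methylpropanamide F3. Excess MeMgBr (THF, −78 → 0 °C) first forms the magnesium phenoxide para to the acetyl group and then converts the amide to methyl ketone 14, which is isolated this time. A second MeMgBr/CeCl3 addition at −78 °C, again on the phenoxide, rejoins the route at 15.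

Step 10. The tertiary cation next to the benzyloxy-bearing carbon may undergo hydride shift or proton loss from C3, which would erase the stereocentre, or may eliminate to the isopropenyl compound instead of being trapped by the phenol. The fallback sets out from 15 and closes the ring at the other C–O bond, so no cation at C2 is needed. Triflation of the phenol (PhNTf2, Et3N, CH2Cl2) gives 4-acetyl-3,5-bis(benzyloxy)-2-[(2R)-2-(benzyloxy)-3-hydroxy-3-methylbutyl]phenyl trifluoromethanesulfonate F4 with the tertiary alcohol untouched. Intramolecular Buchwald–Hartwig-type etherification (Pd(OAc)2, a bulky di-tert-butyl biaryl phosphine, Cs2CO3, toluene, 80 °C) then joins the tertiary alkoxide to C8a, and the route is rejoined at chroman 16.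

**Further compounds**
F1 | step 8 | (4S)-4-benzyl-3-[(benzyloxy)acetyl]oxazolidin-2-one | O=C(COCc1ccccc1)N1[C@@H](Cc2ccccc2)COC1=O
F2 | step 8 | (4S)-3-{(2R)-3-[3-acetyl-2,4-bis(benzyloxy)-6-(tert-butyldimethylsilyloxy)phenyl]-2-(benzyloxy)propanoyl}-4-benzyloxazolidin-2-one | CC(=O)c1c(OCc2ccccc2)cc(O[Si](C)(C)C(C)(C)C)c(C[C@@H](OCc2ccccc2)C(=O)N2[C@@H](Cc3ccccc3)COC2=O)c1OCc1ccccc1
F3 | step 9 | (2R)-3-[3-acetyl-2,4-bis(benzyloxy)-6-hydroxyphenyl]-2-(benzyloxy)-N-methoxy-N-methylpropanamide | CC(=O)c1c(OCc2ccccc2)cc(O)c(C[C@@H](OCc2ccccc2)C(=O)N(C)OC)c1OCc1ccccc1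
F4 | step 10 | 4-acetyl-3,5-bis(benzyloxy)-2-[(2R)-2-(benzyloxy)-3-hydroxy-3-methylbutyl]phenyl trifluoromethanesulfonate | CC(=O)c1c(OCc2ccccc2)cc(OS(=O)(=O)C(F)(F)F)c(C[C@@H](OCc2ccccc2)C(C)(C)O)c1OCc1ccccc1
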